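## Retrosynthetic overview
1. **Macrocycle (last ring):** close C14–C1 by intramolecular B-alkyl Suzuki coupling of a 3-bromo-2,5-dihydrofuran with the 9-BBN adduct of a terminal 1,3-diene.
2. **Oxirane (second ring):** Shi epoxidation of C7=C8 on the open chain, while C3=C4 (allyl ether), C11=C12 (allyl chloride) and C1=C15 (vinyl bromide) are deactivated.
3. **C13/C14 terminus:** SeO2 oxidation of the farnesyl tail, then Cl → CHO → CH=CH2.
4. **Dihydrofuran (first ring):** the C2 alkoxide displaces one arm of a symmetric C15(CH2Cl)2 unit, so there is no alkene-geometry issue. The other arm becomes CH2OAc, and C2 is set by CBS reduction of an α-bromo dienone.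
5. **C1–C2 bond:** α-bromovinyllithium from Br2C=C(CH2Cl)2 adds to (E,E)-farnesal, which supplies C2–C13 and both E-trisubstituted alkenes.

Atom labels use cembrane numbering: C1 is the ring-fusion sp2 carbon, C2 is O–CH, and C15 is the sp2 carbon bearing C16H2–O and C17H2–OAc. The target SMILES decodes as (2R,7R,8R), 3E,11E.

Assumption: isomerically pure (2E,6E)-farnesol is purchased.

## Route

**Step 1**
- Reactants: 1, 1,3-dichloroacetone
- Product: 2, 1,1-dibromo-3-chloro-2-(chloromethyl)prop-1-ene
- Conditions: CBr4 (2 equiv), PPh3 (4 equiv), CH2Cl2, 0 °C, 30 min; then 1, 0 °C → rt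
- Reagents that add atoms: carbon tetrabromide, BrC(Br)(Br)Br (delivers =CBr2)
- Why: Ramirez dibromo-olefination, in which pre-formed Ph3P=CBr2 (no free PPh3) attacks the activated, electron-poor ketone, and the symmetric product has no alkene geometry.

**Step 2**
- Reactants: 3, (2E,6E)-farnesol
- Product: 4, (2E,6E)-farnesal
- Conditions: MnO2 (20 equiv), CH2Cl2, rt
- Reagents that add atoms: none
- Why: Neutral MnO2 allylic oxidation stops at the enal and does not erode the 2E geometry.

**Step 3**
- Reactants: 2 (1.2 equiv); 4
- Product: 5, rac-(5E,9E)-3-bromo-1-chloro-2-(chloromethyl)-6,10,14-trimethylpentadeca-2,5,9,13-tetraen-4-ol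
- Conditions: 2, n-BuLi (1.15 equiv), THF/Et2O/pentane, −110 °C, 10 min; then 4; AcOH/THF quench at −90 °C
- Reagents that add atoms: none
- Why: Br/Li exchange gives the α-bromovinyllithium (alkylidene carbenoid, stable below −100 °C), which adds 1,2 to the enal; the two Br atoms and two CH2Cl arms are equivalent so only one isomer forms, and the cold quench prevents premature racemic ring closure.

**Step 4**
- Reactants: 5
- Product: 6, (5E,9E)-3-bromo-1-chloro-2-(chloromethyl)-6,10,14-trimethylpentadeca-2,5,9,13-tetraen-4-one
- Conditions: Dess–Martin periodinane, NaHCO3, CH2Cl2, 0 °C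
- Reagents that add atoms: none
- Why: Buffered Dess–Martin oxidation of the bis-allylic alcohol tolerates the allylic chlorides, the vinyl bromide and the 5E alkene.

**Step 5**
- Reactants: 6
- Product: 7, (4R,5E,9E)-alcohol (single enantiomer of 5; C4 here is cembrane C2)
- Conditions: Me-CBS (0.5 equiv, enantiomer giving (R)-7), catecholborane (1.8 equiv), toluene, −78 °C
- Reagents that add atoms: none
- Why: In this CBS reduction the twisted tetrasubstituted α-bromoalkenyl group acts as the large substituent and the planar CH=C(Me)R as the small one, so the appropriate enantiomer of the catalyst gives the 2R carbinol, by 1,2-reduction only.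

**Step 6**
- Reactants: 7
- Product: 8, (2R)-3-bromo-4-(chloromethyl)-2-[(1E,5E)-2,6,10-trimethylundeca-1,5,9-trien-1-yl]-2,5-dihydrofuran
- Conditions: NaH (1.1 equiv), THF, 0 °C → rt
- Reagents that add atoms: none
- Why: Intramolecular Williamson etherification (5-exo-tet) can reach only the CH2Cl arm cis to C2, and the C2–O bond is never broken, so the 2R configuration is retained.

**Step 7**
- Reactants: 8
- Product: 9, {(5R)-4-bromo-5-[(1E,5E)-2,6,10-trimethylundeca-1,5,9-trien-1-yl]-2,5-dihydrofuran-3-yl}methyl acetate
- Conditions: KOAc (3 equiv), 18-crown-6 (cat.), DMF, 40 °C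
- Reagents that add atoms: potassium acetate, CC(=O)[O-].[K+]
- Why: SN2 displacement of the remaining primary allylic chloride installs the C17 acetate, and the vinyl bromide is inert to acetate.

**Step 8**
- Reactants: 9
- Product: 10, 9 with the terminal E-methyl oxidised: side chain (1E,5E,9E)-11-hydroxy-2,6,10-trimethylundeca-1,5,9-trien-1-yl
- Conditions: SeO2 (0.3 equiv), t-BuOOH (3 equiv), salicylic acid (0.1 equiv), CH2Cl2, 0 °C → rt, about 60% conversion; then NaBH4, MeOH, 0 °C; recycle 9
- Reagents that add atoms: selenium dioxide, O=[Se]=O, with tert-butyl hydroperoxide, CC(C)(C)OO (one O)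
- Why: Catalytic SeO2 allylic oxidation (ene then [2,3]-shift) selects the E-methyl of the terminal gem-dimethyl alkene, which is the most accessible electron-rich olefin, while C3=C4 and C1=C15 are deactivated by O and Br.

**Step 9**
- Reactants: 10
- Product: 11, the (9E)-11-chloro analogue of 10 (C13–Cl)
- Conditions: NCS, Me2S, CH2Cl2, −20 → 0 °C
- Reagents that add atoms: N-chlorosuccinimide, O=C1CCC(=O)N1Cl (Cl)
- Why: Corey–Kim chlorination converts the primary allylic alcohol to the chloride by SN2 without transposition, and the chloride both deactivates C11=C12 and serves as the later aldehyde precursor.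

**Step 10**
- Reactants: 11
- Product: 12, 11 with a (7R,8R)-epoxide (side-chain C5′–C6′, both R)
- Conditions: D-fructose-derived Shi ketone (0.3 equiv), Oxone (1.4 equiv), K2CO3, Bu4NHSO4, Na2B4O7/Na2EDTA buffer (pH about 10.5), MeCN/DMM, −5 to 0 °C, 2 h
- Reagents that add atoms: Oxone (KHSO5), OOS(=O)(=O)[O-].[K+] (one O, via the dioxirane)
- Why: In this Shi epoxidation the electrophilic dioxirane takes the only undeactivated trisubstituted alkene, and the spiro transition state of the D-fructose ketone gives (R,R)-epoxides from E-trisubstituted olefins under catalyst control, with minor diastereomers and regioisomers removed by chromatography.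

**Step 11**
- Reactants: 12
- Product: 13, the (E)-2-methyl enal (C13 = CHO) otherwise identical to 12
- Conditions: NMO (5 equiv), KI (1 equiv), 4 Å MS, MeCN, rt
- Reagents that add atoms: N-methylmorpholine N-oxide, C[N+]1([O-])CCOCC1 (O)
- Why: Kornblum/Ganem-type N-oxide oxidation proceeds by in situ Finkelstein exchange, SN2 by the N-oxide oxygen and elimination under neutral conditions that spare the epoxide and acetate, and the E-enal is also the thermodynamic isomer.

**Step 12**
- Reactants: 13
- Product: 14, the terminal (E)-3-methyl-1,3-diene (C11=C12(Me)–C13H=C14H2) otherwise identical to 13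
- Conditions: Ph3PCH3Br (1.3 equiv), KHMDS (1.2 equiv), THF, −78 → 0 °C
- Reagents that add atoms: methyltriphenylphosphonium bromide, C[P+](c1ccccc1)(c1ccccc1)c1ccccc1.[Br-] (CH2 = C14)
- Why: Wittig methylenation of the enal at low temperature is far faster than attack on the acetate, the trisubstituted epoxide or the vinyl bromide.

**Step 13**
- Reactants: 14
- Product: 15, lobophynin B
- Conditions: 9-BBN (1.3 equiv), THF, 0 °C → rt; then syringe-pump addition (12 h) to Pd(dppf)Cl2 (15 mol %), AsPh3 (15 mol %), Cs2CO3 (3 equiv), DMF/THF/H2O, 50 °C, final concentration 1 mM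
- Reagents that add atoms: none (9-BBN delivers only H; boron is lost)
- Why: 9-BBN hydroborates only the monosubstituted vinyl terminus of the diene to put boron on C14, and intramolecular B-alkyl Suzuki–Miyaura coupling with the cyclic vinyl bromide forms C14–C1 and the 14-membered ring without touching any stereocentre, the hindered allylic acetate or the isolated epoxide.

## Compound list

| No. | Name | SMILES | Role |
|---|---|---|---|
| 1 | 1,3-dichloroacetone | `O=C(CCl)CCl` | starting material |
| 2 | 1,1-dibromo-3-chloro-2-(chloromethyl)prop-1-ene | `BrC(Br)=C(CCl)CCl` | intermediate |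
| 3 | (2E,6E)-farnesol | `CC(C)=CCC/C(C)=C/CC/C(C)=C/CO` | starting material |
| 4 | (2E,6E)-farnesal | `CC(C)=CCC/C(C)=C/CC/C(C)=C/C=O` | intermediate |
| 5 | racemic bromo bis(chloromethyl) dienol | `CC(C)=CCC/C(C)=C/CC/C(C)=C/C(O)C(Br)=C(CCl)CCl` | intermediate |
| 6 | α-bromo cross-conjugated dienone | `CC(C)=CCC/C(C)=C/CC/C(C)=C/C(=O)C(Br)=C(CCl)CCl` | intermediate |
| 7 | (R)-dienol | `CC(C)=CCC/C(C)=C/CC/C(C)=C/[C@@H](O)C(Br)=C(CCl)CCl` | intermediate |
| 8 | (2R)-3-bromo-4-(chloromethyl)-2-trienyl-2,5-dihydrofuran | `CC(C)=CCC/C(C)=C/CC/C(C)=C/[C@H]1OCC(CCl)=C1Br` | intermediate |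
| 9 | C17 acetate | `CC(C)=CCC/C(C)=C/CC/C(C)=C/[C@H]1OCC(COC(C)=O)=C1Br` | intermediate |
| 10 | C13 (E)-allylic alcohol | `OC/C(C)=C/CC/C(C)=C/CC/C(C)=C/[C@H]1OCC(COC(C)=O)=C1Br` | intermediate |
| 11 | C13 (E)-allylic chloride | `ClC/C(C)=C/CC/C(C)=C/CC/C(C)=C/[C@H]1OCC(COC(C)=O)=C1Br` | intermediate |
| 12 | (7R,8R)-epoxy chloride | `ClC/C(C)=C/CC[C@@]2(C)O[C@@H]2CC/C(C)=C/[C@H]1OCC(COC(C)=O)=C1Br` | intermediate |
| 13 | epoxy enal | `O=C/C(C)=C/CC[C@@]2(C)O[C@@H]2CC/C(C)=C/[C@H]1OCC(COC(C)=O)=C1Br` | intermediate |
| 14 | epoxy diene | `C=C/C(C)=C/CC[C@@]2(C)O[C@@H]2CC/C(C)=C/[C@H]1OCC(COC(C)=O)=C1Br` | intermediate |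
| 15 | lobophynin B, (2R,7R,8R) | `CC(=O)OCC1=C2CC/C(C)=C/CC[C@@]3(C)O[C@@H]3CC/C(C)=C/[C@H]2OC1` | target |

## Step count
- Total steps: 13
- Longest linear sequence: 12 (steps 2–13, from farnesol)

## Steps most likely to fail
1. **Step 13 (macrocyclic B-alkyl Suzuki).**
   - Risk: the vinyl bromide is hindered, the coupling runs at high dilution, and an allylic acetate is present.
   - Fallback: change the ring-closing bond. Couple the diene-derived borane intermolecularly with the bis-OTBS analogue of 2 (mono-coupling of the gem-dibromide) on a chain carrying a C2 enal. Close C1–C2 by Ni/Cr (Nozaki–Hiyama–Kishi) macrocyclisation, correct C2 by oxidation and CBS reduction, then desilylate, close the ether and acetylate.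
2. **Step 10 (Shi epoxidation).**
   - Risk: site selectivity against C3=C4, and survival of the allylic chloride at pH 10.5.
   - Fallback: install the epoxide first. Epoxidise (2E,6E,10E)-12-chlorofarnesyl acetate, where both flanking alkenes carry allylic withdrawing groups. Then run the NMO oxidation and Wittig, deacetylate, oxidise with MnO2, and join to 2 as in steps 3–7. This is one step longer.
3. **Step 3 (carbenoid bearing allylic chlorides).**
   - Risk: decomposition of the carbenoid or premature racemic cyclisation.
   - Fallback: avoid the carbenoid. Homologate 4 to the (E)-enyne with the Ohira–Bestmann reagent, add its acetylide to 1, and use an NBS/Au(I) halogen-intercepted Meyer–Schuster rearrangement of the tertiary propargylic alcohol. This gives bromodienone 6 directly.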